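**The unit.** A percentage point of share was my unit, because a repeated reading scatters by 2 percentage points and the questions are asked in shares.

| setting | larch | maple | elm | spring | midnight | noon |
|---|---|---|---|---|---|---|
| solid substrate | 0.25 mM | 0.38 mM | 0.50 mM | 0.50 mM | 0.50 mM | 0.50 mM |
| gas | 0.12 mM (held) | 0.12 mM (held) | 0.12 mM (held) | 0.12 mM (held) | 0.12 mM (held) | 0.12 mM (held) |
| free catalyst | 1 µM | 1 µM | 2 µM | 1.0 µM | 1.0 µM | 1.0 µM |
| temperature | 38 °C | 65 °C | 38 °C | 75 °C | 25 °C | 50 °C |
| remark | run made earlier | run made earlier | run made earlier |  |  |  |
| time |  |  |  | 4.0 min | 4.0 min | 4.0 min |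

| run | time / min | target / % | isomer of the product / % |
|---|---|---|---|
| larch | 1.50 | 44 | 29 |
| larch | 2.50 | 51 | 44 |
| larch | 4.00 | 57 | 48 |
| larch | 5.00 | 56 | 45 |
| larch | 8.00 | 52 | 45 |
| larch | 12.0 | 51 | 45 |
| larch | 20.0 | 55 | 45 |
| maple | 0.833 | 60 | 13 |
| maple | 1.50 | 81 | 14 |
| maple | 2.00 | 87 | 14 |
| maple | 3.00 | 85 | 16 |
| maple | 4.00 | 82 | 17 |
| maple | 5.00 | 83 | 15 |
| elm | 1.50 | 49 | 35 |
| elm | 5.00 | 59 | 46 |
| elm | 8.00 | 55 | 47 |
| elm | 15.0 | 56 | 45 |
| elm | 20.0 | 56 | 44 |

(standard deviation of a reading: 2 percentage points)

- solid substrate is a solid; its amount is given per volume of the solution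
- at the start none of the solid substrate is in solution
- at the start none of the gas is in solution
- what has only dissolved of solid substrate counts as not reacted

1. the flask that comes out highest in share of target in all that became target or isomer of the product, or "all alike" when all lie within 1.5 percentage points (spring / midnight / noon / all alike)
2. share of target in all that became target or isomer of the product, spring
3. share of target in all that became target or isomer of the product, midnight
4. share of target in all that became target or isomer of the product, noon

**First instants.** Neither solid substrate nor gas stood in solution at the start, so each flask had to dissolve them first.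

**The middle.** At 1.50 min the larch run had 44% target and 29% isomer of the product, so target held 60.3% of what had formed. This share is also called the selectivity.

**The end.** The last three larch readings gave a ratio of target to isomer of 1.17, and the elm run, with doubled charges, read 1.23. The maple run, warmer, read 5.21. I took these flat ratios as equilibrium between target and isomer, that is thermodynamic control, and the early larch excess of 6.3 points as a trace of kinetic control, though it rests on one reading.

**The reckoning.** I drew the logarithm of the ratio straight against temperature through larch and maple. That gave the plateau share, the share once the readings stop moving: 36.3% for midnight, 69.4% for noon and 90.1% for spring.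

**The crossing.** A plateau counts only if the reading comes after the filling. Larch had nearly filled by 2.50 min, and midnight carries twice its solid substrate per catalyst. Scaling gave 5.00 min before any allowance for the cold, which is longer than the 4.0 min allowed. So I put midnight above its plateau, by something like larch's excess.

The forecast named spring and gave 89%, 37% and 71% for spring, midnight and noon, reasoning that “target and isomer do not interconvert”, whereas my midnight stood higher.

**The result.** The flask gave spring highest at 90.7%, with noon at 71.4% and midnight at 48.6%. Midnight still held 17.5% of the charge as starting material at 4.00 min, and at 40.0 min its share read 33.7%. Against my plateau share of 36.3%, midnight at the asked time stood 12 points higher, and against its own share at 40.0 min it stood 15 points higher.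

    coupling partner + free catalyst ⇌ catalyst intermediate A (K = 3000 /M, k = 1.67 × 10⁵ /M/s, Ea = 32.0 kJ/mol, ΔH = −2.00 kJ/mol)
    starting material + catalyst intermediate A → catalyst intermediate B (k = 1.31 × 10⁵ /M/s, Ea = 26.0 kJ/mol)
    catalyst intermediate B → catalyst intermediate C (k = 112 /s, Ea = 54.0 kJ/mol)
    catalyst intermediate C → free catalyst + target (k = 106 /s, Ea = 61.0 kJ/mol)
    target ⇌ isomer of the product (K = 0.400, k = 0.112 /s, Ea = 77.0 kJ/mol, ΔH = −51.0 kJ/mol)
    solid substrate ⇌ starting material, rate k6*(cs6 - [starting material]) while solid is left; crystals form when [starting material] > cs6 (solubility = 0.290 mM, k = 0.218 /s)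
    gas ⇌ coupling partner, rate k7*(csat - [coupling partner]) (kL = 0.192 /s)
    (constants at 50 °C)

**Second flask.** Noon read at 1.0 min, a quarter of the asked time, has the plateau share 69.4%, and I placed its early reading above that. The computed flask gives 72.7%, with 47.8% of the charge still starting material.

The numbers in the tables are simulated on assumed constants.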